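**Retrosynthetic overview**

1. Target ⇐ global O-demethylation. The dihydrofuran on ring B (the resorcinol ring next to the ring alkene) ⇐ acid-mediated cycloetherification of a 4-methoxybenzylic carbinol, made from an aroyl ketone by transfer hydrogenation with dynamic kinetic resolution, which sets the C5 methine (dibenzo[a,d]cycloheptene numbering).
2. Seven-membered ring ⇐ gold-catalysed (4+3) annulation forming C5–C4a (aryl–C(sp3)) and C10–C9a (vinyl–aryl) in one operation. The α-diazo ketone carrying ring C gives three ring atoms (C5, C5a, C9a); a diaryl alkyne built on ring B gives four (C4a, C11a, C11, C10).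
3. Enabling feature: ring B is a resorcinol bis-ether with the alkyne meta to both oxygens, so its two carbons ortho to the alkyne are equivalent and each is ortho/para to oxygen. The receiving carbon of ring C (C7 of the benzofuran) is ortho to the furan oxygen and para to the C4 oxygen. The 4-oxygenated aryl group polarises the alkyne for 7-endo attack.
4. Diazo ketone ⇐ Pd α-arylation of 4'-methoxyacetophenone with a 6-bromo-2,3-dihydrobenzofuran, then diazo transfer. The bromo-dihydrobenzofuran (ring C unit, two stereocentres) ⇐ enantioselective rhodium carbene C–H insertion of a diaryl diazomethane, then C2 epimerisation to trans.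
5. Order of ring formation: dihydrofuran on ring C (step 6) → seven-membered ring (step 12) → dihydrofuran on ring B (step 14).

Key step: step 12

Assumption: the catalyst antipode written, RuCl(p-cymene)[(S,S)-TsDPEN] in step 13, is taken as the one that gives (5S) in 21; if the sense of induction is the opposite, the mirror-image catalyst is used without other change. In step 6, Rh2(PTAD)4 is defined as the antipode that gives (3R) in 10.

**Route**

Step 1
Reactants: 1 4-bromo-2,6-dimethoxybenzaldehyde; 2 3,5-dimethoxyphenylmagnesium chloride (1 M in THF)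
Product: 3 (4-bromo-2,6-dimethoxyphenyl)(3,5-dimethoxyphenyl)methanol (racemic)
Conditions: THF, 0 °C to rt; aq. NH4Cl
Reagents that add atoms: none
Why: Grignard 1,2-addition to the aldehyde, the only electrophile that reacts at 0 °C (the aryl bromide is inert); the carbinol centre forms racemic and is removed in step 2.

Step 2
Reactants: 3 (4-bromo-2,6-dimethoxyphenyl)(3,5-dimethoxyphenyl)methanol
Product: 4 (4-bromo-2,6-dimethoxyphenyl)(3,5-dimethoxyphenyl)methanone
Conditions: Dess–Martin periodinane, CH2Cl2, rt
Reagents that add atoms: none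
Why: Dess–Martin oxidation of the hindered diaryl carbinol to the benzophenone under neutral conditions that leave the aryl bromide and the methyl ethers untouched.

Step 3
Reactants: 4 (4-bromo-2,6-dimethoxyphenyl)(3,5-dimethoxyphenyl)methanone
Product: 5 (4-bromo-2-hydroxy-6-methoxyphenyl)(3,5-dimethoxyphenyl)methanone
Conditions: BCl3 (1.2 equiv), CH2Cl2, −78 to 0 °C; then H2O
Reagents that add atoms: none
Why: Chelation-controlled demethylation, in which BCl3 binds the carbonyl oxygen and cleaves only a methoxy group ortho to the ketone through the six-membered boron chelate; the two ortho methoxy groups are equivalent, so one monophenol should result.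

Step 4
Reactants: 5 (4-bromo-2-hydroxy-6-methoxyphenyl)(3,5-dimethoxyphenyl)methanone; 6 4-methoxybenzyl chloride
Product: 7 {4-bromo-2-methoxy-6-[(4-methoxybenzyl)oxy]phenyl}(3,5-dimethoxyphenyl)methanone
Conditions: K2CO3, NaI (cat.), DMF, 60 °C
Reagents that add atoms: none
Why: Williamson ether synthesis on the hydrogen-bonded phenol (iodide catalysis, warm DMF) installs the 4-methoxybenzyl group whose CH2 and aryl ring become C2 and the 2-aryl group of the dihydrobenzofuran.

Step 5
Reactants: 7 {4-bromo-2-methoxy-6-[(4-methoxybenzyl)oxy]phenyl}(3,5-dimethoxyphenyl)methanone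
Product: 8 hydrazone of 7 (E/Z mixture)
Conditions: N2H4·H2O (10 equiv), AcOH (cat.), n-BuOH, 110 °C
Reagents that add atoms: hydrazine (used as the hydrate), NN
Why: Hydrazone formation by acid-catalysed condensation of the ketone with excess hydrazine, run hot because the benzophenone is di-ortho-substituted.

Step 6
Reactants: 8 hydrazone of 7
Product: 10 (2S,3R)-6-bromo-3-(3,5-dimethoxyphenyl)-4-methoxy-2-(4-methoxyphenyl)-2,3-dihydro-1-benzofuran (2,3-cis), via diazoalkane 9 (not isolated)
Conditions: MnO2, CH2Cl2, 0 °C; filtrate added to Rh2(PTAD)4 (1 mol %, antipode chosen for (3R) in 10; dirhodium tetrakis[(1-adamantyl)(N-phthalimido)acetate]), CH2Cl2, 0 °C to rt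
Reagents that add atoms: none
Why: Oxidation of the hydrazone gives diaryl diazomethane 9, whose donor/donor rhodium carbene undergoes intramolecular 1,5 C–H insertion into the benzylic ether CH2 (activated by oxygen and the 4-methoxyphenyl ring, preferred over the OCH3 on the other ortho position); the chiral carboxylate ligands should fix C3 as (R), while C2 is expected mainly cis and is corrected in step 7.

Step 7
Reactants: 10 (2S,3R)-6-bromo-3-(3,5-dimethoxyphenyl)-4-methoxy-2-(4-methoxyphenyl)-2,3-dihydro-1-benzofuran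
Product: 11 (2R,3R)-6-bromo-3-(3,5-dimethoxyphenyl)-4-methoxy-2-(4-methoxyphenyl)-2,3-dihydro-1-benzofuran (2,3-trans)
Conditions: CF3CO2H (10 vol %), CH2Cl2, 0 °C to rt
Reagents that add atoms: none
Why: Acid-mediated epimerisation (reversible C2–O heterolysis to the 4-methoxybenzylic cation and re-closure) should convert the cis isomer into the thermodynamically favoured trans isomer without touching C3, giving (2R,3R).

Step 8
Reactants: 11 (2R,3R)-6-bromo-3-(3,5-dimethoxyphenyl)-4-methoxy-2-(4-methoxyphenyl)-2,3-dihydro-1-benzofuran; 12 4'-methoxyacetophenone (1.5 equiv)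
Product: 13 2-[(2R,3R)-3-(3,5-dimethoxyphenyl)-4-methoxy-2-(4-methoxyphenyl)-2,3-dihydro-1-benzofuran-6-yl]-1-(4-methoxyphenyl)ethan-1-one
Conditions: Pd2(dba)3 (1.5 mol %), Xantphos (3.6 mol %), NaOt-Bu, THF, 70 °C
Reagents that add atoms: none
Why: Palladium-catalysed α-arylation of a methyl ketone enolate (oxidative addition of the aryl bromide to zerovalent palladium, enolate transfer, reductive elimination), mono-selective with the wide-bite-angle ligand and excess ketone.

Step 9
Reactants: 13 the deoxybenzoin from step 8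
Product: 14 2-diazo-2-[(2R,3R)-3-(3,5-dimethoxyphenyl)-4-methoxy-2-(4-methoxyphenyl)-2,3-dihydro-1-benzofuran-6-yl]-1-(4-methoxyphenyl)ethan-1-one
Conditions: 4-acetamidobenzenesulfonyl azide, DBU, MeCN, 0 °C to rt
Reagents that add atoms: 4-acetamidobenzenesulfonyl azide, CC(=O)Nc1ccc(cc1)S(=O)(=O)N=[N+]=[N-]
Why: Regitz diazo transfer to the benzylic methylene activated by both the aryl ring and the ketone, which gives the donor/acceptor diazo compound needed for the key step.

Step 10
Reactants: 15 5-bromobenzene-1,3-diol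
Product: 16 1-bromo-3,5-bis(methoxymethoxy)benzene
Conditions: ClCH2OCH3 (2.5 equiv), i-Pr2NEt, CH2Cl2, 0 °C to rt
Reagents that add atoms: chloromethyl methyl ether, COCCl
Why: Acetal protection of both phenols as methoxymethyl ethers, which keeps ring B electron-rich and symmetric and can be removed by mild acid in step 14.

Step 11
Reactants: 16 1-bromo-3,5-bis(methoxymethoxy)benzene; 17 4-ethynylanisole
Product: 18 1-[(4-methoxyphenyl)ethynyl]-3,5-bis(methoxymethoxy)benzene
Conditions: Pd(PPh3)2Cl2 (3 mol %), CuI (5 mol %), Et3N/THF, 65 °C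
Reagents that add atoms: none
Why: Sonogashira coupling of the aryl bromide with the terminal alkyne gives the diaryl alkyne that carries four of the seven ring atoms.

Step 12
Reactants: 14 the α-diazo ketone from step 9; 18 1-[(4-methoxyphenyl)ethynyl]-3,5-bis(methoxymethoxy)benzene (1.5 equiv)
Product: 20 annulated ketone (5-(4-methoxybenzoyl)-10-(4-methoxyphenyl)-2,4-bis(methoxymethoxy)-5H-dibenzo[a,d]cycloheptene whose C5a–C9a benzo ring is ring C of 11; C5 both epimers), via diaryl ketone 19 (not isolated)
Conditions: [(2,4-t-Bu2C6H3O)3P]AuCl (5 mol %), AgSbF6 (5 mol %), CH2Cl2, slow addition of 14 at 0 °C to rt; then (CF3)2CHOH added, 40 °C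
Reagents that add atoms: none
Why: Proposed new method: the cationic phosphite–gold complex should convert 14 into an electrophilic gold carbene that ring B of 18 attacks at a carbon ortho to the alkyne (Friedel–Crafts-type C–H functionalisation, loss of N2) to give 19, and the same π-acid should then activate the alkyne of 19 for anti attack by C7 of the dihydrobenzofuran ring (ring C) on the alkyne carbon that carries the 4-methoxyphenyl group, followed by protodeauration. The closest known reaction types are the gold- and rhodium-catalysed para-selective C–H functionalisation of phenol ethers by aryl diazo carbonyl compounds and the gold- or acid-mediated 7-endo-dig hydroarylation of 2-alkynyl diarylmethanes, including formal (5+2) annulations of 2-alkynylbenzyl alcohols with arenes; their union in one (4+3) annulation is the new element. The seven-membered ring closes in the 7-endo-dig mode, and anti addition of arene and proton makes the new ring alkene cis, as the ring requires. The one new stereocentre, C5, forms without control and is kept epimerisable next to the ketone on purpose, to be set in step 13. Selectivity needed and its source: the site on ring B is fixed by the twofold symmetry of the resorcinol bis-ether (both carbons ortho to the alkyne are equivalent and para to an oxygen, the carbon between the oxygens is the more hindered); 7-endo over 6-exo closure by the 4-methoxyphenyl group, which places the positive charge on the distal alkyne carbon; C7 over C5 of ring C because C7 is flanked only by the ring oxygen whereas C5 is shielded by the C4 methoxy group buttressed by the C3 aryl group. Attack of the ketone oxygen on the alkyne is disfavoured by the same alkyne polarisation and by hydrogen bonding of the carbonyl group to (CF3)2CHOH.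

Step 13
Reactants: 20 annulated ketone
Product: 21 carbinol ((5S)-5-[(S)-hydroxy(4-methoxyphenyl)methyl] analogue of 20; ring C dihydrofuran (2R,3R))
Conditions: RuCl(p-cymene)[(S,S)-TsDPEN] (5 mol %), HCO2H/Et3N (5:2), DMF, 40 °C
Reagents that add atoms: none
Why: Noyori asymmetric transfer hydrogenation with dynamic kinetic resolution: C5 of the α,α-diaryl ketone epimerises through its enol under the reaction conditions while the chiral ruthenium hydride reduces one C5 epimer faster and from one carbonyl face, which should set C5 as (S) (and the carbinol carbon, drawn (S), whose configuration is erased in step 14).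

Step 14
Reactants: 21 carbinol
Product: 23 hexamethyl ether of the target (all phenols as OCH3 except the ring B phenol; (5S); ring B dihydrofuran C2 (S) and trans; ring C dihydrofuran (2R,3R)), via triol 22 (not isolated)
Conditions: HCl (3 M in MeOH), THF, 45 °C
Reagents that add atoms: none
Why: Acid cleaves both methoxymethyl acetals and ionises the 4-methoxybenzylic alcohol, and the freed ortho phenol of ring B closes the dihydrofuran by SN1 cycloetherification (5-exo trapping of the benzylic cation) under thermodynamic control, so the fixed C5 centre should place the new 2-aryl group trans and give (S) at the O-bearing carbon.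

Step 15
Reactants: 23 hexamethyl ether of the target
Product: 24 CNP0325907.1 (target)
Conditions: BBr3 (15 equiv), CH2Cl2, −78 to 0 °C; then MeOH/H2O
Reagents that add atoms: none
Why: Global demethylation of the six aryl methyl ethers with BBr3 (Lewis acid–base adduct, bromide attack on methyl, hydrolysis of the aryl borates), run cold because 2-aryl dihydrobenzofurans ionise reversibly under Lewis acid and should return to the favoured trans isomers.

**Compound list**

1 | 4-bromo-2,6-dimethoxybenzaldehyde | COc1cc(Br)cc(OC)c1C=O | starting material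
2 | 3,5-dimethoxyphenylmagnesium chloride | COc1cc(OC)cc([Mg]Cl)c1 | starting material
3 | (4-bromo-2,6-dimethoxyphenyl)(3,5-dimethoxyphenyl)methanol, racemic | COc1cc(OC)cc(C(O)c2c(OC)cc(Br)cc2OC)c1 | intermediate
4 | (4-bromo-2,6-dimethoxyphenyl)(3,5-dimethoxyphenyl)methanone | COc1cc(OC)cc(C(=O)c2c(OC)cc(Br)cc2OC)c1 | intermediate
5 | (4-bromo-2-hydroxy-6-methoxyphenyl)(3,5-dimethoxyphenyl)methanone | COc1cc(OC)cc(C(=O)c2c(O)cc(Br)cc2OC)c1 | intermediate
6 | 4-methoxybenzyl chloride | COc1ccc(CCl)cc1 | starting material
7 | {4-bromo-2-methoxy-6-[(4-methoxybenzyl)oxy]phenyl}(3,5-dimethoxyphenyl)methanone | COc1ccc(COc2cc(Br)cc(OC)c2C(=O)c2cc(OC)cc(OC)c2)cc1 | intermediate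
8 | hydrazone of 7 (E/Z mixture) | COc1ccc(COc2cc(Br)cc(OC)c2C(=NN)c2cc(OC)cc(OC)c2)cc1 | intermediate
9 | 5-bromo-2-[diazo(3,5-dimethoxyphenyl)methyl]-1-methoxy-3-[(4-methoxybenzyl)oxy]benzene | COc1ccc(COc2cc(Br)cc(OC)c2C(=[N+]=[N-])c2cc(OC)cc(OC)c2)cc1 | intermediate (not isolated)
10 | (2S,3R)-6-bromo-3-(3,5-dimethoxyphenyl)-4-methoxy-2-(4-methoxyphenyl)-2,3-dihydro-1-benzofuran (cis) | O1[C@H](c2ccc(OC)cc2)[C@H](c2cc(OC)cc(OC)c2)c2c(OC)cc(Br)cc12 | intermediate
11 | (2R,3R)-6-bromo-3-(3,5-dimethoxyphenyl)-4-methoxy-2-(4-methoxyphenyl)-2,3-dihydro-1-benzofuran (trans) | O1[C@@H](c2ccc(OC)cc2)[C@H](c2cc(OC)cc(OC)c2)c2c(OC)cc(Br)cc12 | intermediate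
12 | 4'-methoxyacetophenone | CC(=O)c1ccc(OC)cc1 | starting material
13 | 2-[(2R,3R)-3-(3,5-dimethoxyphenyl)-4-methoxy-2-(4-methoxyphenyl)-2,3-dihydro-1-benzofuran-6-yl]-1-(4-methoxyphenyl)ethan-1-one | O1[C@@H](c2ccc(OC)cc2)[C@H](c2cc(OC)cc(OC)c2)c2c(OC)cc(CC(=O)c3ccc(OC)cc3)cc12 | intermediate
14 | 2-diazo analogue of 13 (diazo on the methylene carbon) | O1[C@@H](c2ccc(OC)cc2)[C@H](c2cc(OC)cc(OC)c2)c2c(OC)cc(C(=[N+]=[N-])C(=O)c3ccc(OC)cc3)cc12 | intermediate
15 | 5-bromobenzene-1,3-diol | Oc1cc(O)cc(Br)c1 | starting material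
16 | 1-bromo-3,5-bis(methoxymethoxy)benzene | COCOc1cc(OCOC)cc(Br)c1 | intermediate
17 | 4-ethynylanisole | COc1ccc(C#C)cc1 | starting material
18 | 1-[(4-methoxyphenyl)ethynyl]-3,5-bis(methoxymethoxy)benzene | COCOc1cc(OCOC)cc(C#Cc2ccc(OC)cc2)c1 | intermediate
19 | 2-[(2R,3R)-dihydrobenzofuran-6-yl unit of 11]-2-{2-[(4-methoxyphenyl)ethynyl]-4,6-bis(methoxymethoxy)phenyl}-1-(4-methoxyphenyl)ethan-1-one, both epimers at C2 of the ethanone | O1[C@@H](c2ccc(OC)cc2)[C@H](c2cc(OC)cc(OC)c2)c2c(OC)cc(C(C(=O)c3ccc(OC)cc3)c3c(OCOC)cc(OCOC)cc3C#Cc3ccc(OC)cc3)cc12 | intermediate (not isolated)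
20 | annulated ketone: 5H-dibenzo[a,d]cycloheptene with 4-methoxybenzoyl at C5 (both epimers), 4-methoxyphenyl at C10, OCH2OCH3 at C2 and C4; the C5a–C9a benzo ring is the benzo ring of the (2R,3R)-dihydrobenzofuran of 11 (its C6 = C5a, its C7 = C9a) | COc1ccc(C2=Cc3cc(OCOC)cc(OCOC)c3C(C(=O)c3ccc(OC)cc3)c3cc(OC)c4c(c32)O[C@@H](c2ccc(OC)cc2)[C@@H]4c2cc(OC)cc(OC)c2)cc1 | intermediate
21 | carbinol: as 20 but with (5S)-5-[(S)-hydroxy(4-methoxyphenyl)methyl] | COc1ccc(C2=Cc3cc(OCOC)cc(OCOC)c3[C@@H]([C@H](O)c3ccc(OC)cc3)c3cc(OC)c4c(c32)O[C@@H](c2ccc(OC)cc2)[C@@H]4c2cc(OC)cc(OC)c2)cc1 | intermediate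
22 | triol: 21 with both methoxymethyl ethers cleaved to phenols | COc1ccc(C2=Cc3cc(O)cc(O)c3[C@@H]([C@H](O)c3ccc(OC)cc3)c3cc(OC)c4c(c32)O[C@@H](c2ccc(OC)cc2)[C@@H]4c2cc(OC)cc(OC)c2)cc1 | intermediate (not isolated)
23 | hexamethyl ether of the target: ring B phenol free; (5S); ring B dihydrofuran C2 (S), trans; ring C dihydrofuran (2R,3R) | COc1ccc(C2=Cc3cc(O)cc4c3[C@H](c3cc(OC)c5c(c32)O[C@@H](c2ccc(OC)cc2)[C@@H]5c2cc(OC)cc(OC)c2)[C@@H](c2ccc(OC)cc2)O4)cc1 | intermediate
24 | CNP0325907.1: heptaphenol; (5S); ring B dihydrofuran C2 (S), trans; ring C dihydrofuran (2R,3R) | Oc1ccc(C2=Cc3cc(O)cc4c3[C@H](c3cc(O)c5c(c32)O[C@@H](c2ccc(O)cc2)[C@@H]5c2cc(O)cc(O)c2)[C@@H](c2ccc(O)cc2)O4)cc1 | target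

**Step count and risks**

Total step count: 15. Longest linear sequence: 13 (steps 1–9 and 12–15).

Steps most likely to fail:

1. Step 12 (Proposed new method). The gold carbene may dimerise or cyclopropenate the alkyne instead of substituting ring B. After the first bond has formed, the ketone oxygen (6-exo closure) or C5 of ring C may attack the activated alkyne in place of C7. The fallback uses known reaction types and removes the carbonyl group before the π-acid step; it sets out from 14 and 18 and comes back at 21. Rh2(OAc)4-catalysed aromatic C–H functionalisation of 18 by 14 (CH2Cl2, slow addition) gives 19, which is now isolated. Transfer hydrogenation with dynamic kinetic resolution under the step 13 conditions gives the acyclic (1S,2S)-carbinol F1. Et3SiOSO2CF3/2,6-lutidine gives the triethylsilyl ether F2. [(2-biphenylyl)(t-Bu)2P]Au(NCMe)SbF6 (5 mol %, CH2Cl2, 40 °C) closes the seven-membered ring by 7-endo-dig hydroarylation to the cyclised silyl ether F3. Bu4NF in THF then gives 21.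

2. Step 13. Hydride transfer to the hindered aryl ketone may be slow, and the catalyst may discriminate poorly between the two interconverting C5 epimers, which would give low diastereoselectivity at C5. The fallback drops reagent control; it sets out from 20 and comes back at 23. NaBH4 (MeOH/THF, 0 °C) gives the carbinol mixture F4 (both C5 epimers). The step 14 conditions cyclise both epimers to trans dihydrofurans. Because the (2R,3R) ring C unit makes them diastereomers, 23 is separated from the unwanted (5R) diastereomer F5 by preparative HPLC.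

3. Step 6. The di-ortho-substituted diazoalkane may form incompletely or give the azine. The carbene may insert with low enantioselectivity or into the methoxy group instead of the benzylic ether. The fallback is racemic ring construction followed by resolution; it sets out from 7 and comes back at 11. The phosphazene base P4-t-Bu (benzene, 80 °C) induces intramolecular addition of the benzylic ether carbanion to the ketone and dehydration, giving the benzofuran F6. Ionic hydrogenation with Et3SiH/CF3CO2H gives the racemic trans-dihydrobenzofuran F7. Preparative chiral-phase HPLC gives 11 and the (2S,3S) enantiomer F8, which is discarded.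

Further compounds
F1 | step 12 | (1S,2S)-2-[(2R,3R)-dihydrobenzofuran-6-yl unit of 11]-2-{2-[(4-methoxyphenyl)ethynyl]-4,6-bis(methoxymethoxy)phenyl}-1-(4-methoxyphenyl)ethan-1-ol | O1[C@@H](c2ccc(OC)cc2)[C@H](c2cc(OC)cc(OC)c2)c2c(OC)cc([C@H]([C@H](O)c3ccc(OC)cc3)c3c(OCOC)cc(OCOC)cc3C#Cc3ccc(OC)cc3)cc12
F2 | step 12 | triethylsilyl ether of F1 | O1[C@@H](c2ccc(OC)cc2)[C@H](c2cc(OC)cc(OC)c2)c2c(OC)cc([C@H]([C@H](O[Si](CC)(CC)CC)c3ccc(OC)cc3)c3c(OCOC)cc(OCOC)cc3C#Cc3ccc(OC)cc3)cc12
F3 | step 12 | triethylsilyl ether of 21 | COc1ccc(C2=Cc3cc(OCOC)cc(OCOC)c3[C@@H]([C@H](O[Si](CC)(CC)CC)c3ccc(OC)cc3)c3cc(OC)c4c(c32)O[C@@H](c2ccc(OC)cc2)[C@@H]4c2cc(OC)cc(OC)c2)cc1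
F4 | step 13 | carbinol from 20 as a mixture of epimers at C5 and at the carbinol carbon | COc1ccc(C2=Cc3cc(OCOC)cc(OCOC)c3C(C(O)c3ccc(OC)cc3)c3cc(OC)c4c(c32)O[C@@H](c2ccc(OC)cc2)[C@@H]4c2cc(OC)cc(OC)c2)cc1
F5 | step 13 | diastereomer of 23 with (5R) and (R)-configured C2 in the ring B dihydrofuran (trans), ring C dihydrofuran (2R,3R) | COc1ccc(C2=Cc3cc(O)cc4c3[C@@H](c3cc(OC)c5c(c32)O[C@@H](c2ccc(OC)cc2)[C@@H]5c2cc(OC)cc(OC)c2)[C@H](c2ccc(OC)cc2)O4)cc1
F6 | step 6 | 6-bromo-3-(3,5-dimethoxyphenyl)-4-methoxy-2-(4-methoxyphenyl)-1-benzofuran | COc1ccc(cc1)-c1oc2cc(Br)cc(OC)c2c1-c1cc(OC)cc(OC)c1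
F7 | step 6 | racemic trans-6-bromo-3-(3,5-dimethoxyphenyl)-4-methoxy-2-(4-methoxyphenyl)-2,3-dihydro-1-benzofuran | O1[C@@H](c2ccc(OC)cc2)[C@H](c2cc(OC)cc(OC)c2)c2c(OC)cc(Br)cc12.O1[C@H](c2ccc(OC)cc2)[C@@H](c2cc(OC)cc(OC)c2)c2c(OC)cc(Br)cc12
F8 | step 6 | (2S,3S)-6-bromo-3-(3,5-dimethoxyphenyl)-4-methoxy-2-(4-methoxyphenyl)-2,3-dihydro-1-benzofuran | O1[C@H](c2ccc(OC)cc2)[C@@H](c2cc(OC)cc(OC)c2)c2c(OC)cc(Br)cc12
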